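**Plan**

1. Retrosynthesis: cut the ester C3–O bond first (Mitsunobu union of a 2,3-trans alcohol with the Z-acid, with inversion), then O1–C2 and C3a–C3 of the dihydrofuran ring together, then the acid at its C2–CO2H bond.
2. Enabling feature: C2 carries the isopropenyl group and is therefore an allylic carbon bound to O1, and C3 carries oxygen. C3–C2–C(CH3)=CH2 is thus a 1-oxygenated isoprene, and the O1–C7a–C3a edge of the benzene ring is an ortho-iodophenol. This is the retron of a palladium Heck/π-allyl (3+2) heteroannulation.
3. Forward, core: 1 is iodinated at C5 to 2; enal 3 gives the (E)-silyloxy diene 4; 2 + 4 close the dihydrofuran ring (the only ring made) to 5 with both stereocentres; desilylation gives trans-diol 6.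
4. Forward, acid and union: 7 → stannane 8 → (via 9) hydroxy acid 10 → acetate 11; 6 + 11 → target 12.
5. Stereochemistry: C3 comes from the chiral ligand in the aryl-transfer step; C2 is relayed from C3 as 2,3-trans in the ring closure; the Mitsunobu step inverts C3 to give 2,3-cis (2S,3S); the Z-alkene of the acid comes from trans-hydrostannation.

Key step: step 3

Remark: the sense of asymmetric induction of the chiral ligand in step 3 cannot be predicted with certainty; the ligand antipode that gives the (3R) series is assumed (both antipodes are available).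

**Step 1**
Reactants: 1 1-(2,4-dihydroxyphenyl)ethan-1-one
Product: 2 1-(2,4-dihydroxy-5-iodophenyl)ethan-1-one
Conditions: BnMe3N·ICl2 (1.05 equiv), NaHCO3, CH2Cl2/MeOH, rt
Reagents that add atoms: benzyltrimethylammonium dichloroiodate, C[N+](C)(C)Cc1ccccc1.Cl[I-]Cl
Why: Electrophilic aromatic substitution (iodination) should take place at C5, the unhindered position ortho to the free 4-OH and para to the 2-OH, because C3 is flanked by two oxygen substituents.

**Step 2**
Reactants: 3 3-methylbut-2-enal
Product: 4 (E)-triisopropyl[(3-methylbuta-1,3-dien-1-yl)oxy]silane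
Conditions: TIPSOTf, Et3N, CH2Cl2, 0 °C to rt; distillation
Reagents that add atoms: triisopropylsilyl trifluoromethanesulfonate, CC(C)[Si](OS(=O)(=O)C(F)(F)F)(C(C)C)C(C)C
Why: Silyl-triflate-mediated soft enolisation (O-silylation to the silyloxocarbenium ion, then γ-deprotonation by the amine) should give the silyl dienol ether, the (1E) geometry following from the preferred s-trans conformer of the activated enal.

**Step 3**
Reactants: 2 1-(2,4-dihydroxy-5-iodophenyl)ethan-1-one; 4 (E)-triisopropyl[(3-methylbuta-1,3-dien-1-yl)oxy]silane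
Product: 5 1-[(2S,3R)-6-hydroxy-2-(prop-1-en-2-yl)-3-[(triisopropylsilyl)oxy]-2,3-dihydro-1-benzofuran-5-yl]ethan-1-one
Conditions: Pd2(dba)3 (2.5 mol %), BINOL-derived N,N-bis(1-phenylethyl)phosphoramidite (6 mol %; both phenylethyl centres opposite in descriptor to the axis; ligand antipode chosen for the 3R product), Ag2CO3 (1.0 equiv), 4 (2 equiv), 1,4-dioxane, 50–60 °C
Reagents that add atoms: none
Why: Proposed new method: zerovalent palladium inserts into the C–I bond of 2, silver removes iodide, and the cationic arylpalladium species adds syn across the enol-ether C1=C2 bond of 4, the aryl group going to the oxygen-bearing C1 and palladium to C2, where it is held as an η3-allyl over C2–C3–C4; the ortho phenoxide then bonds to the internal allyl terminus C2 and zerovalent palladium is released. The closest known reaction types are the Heck/Tsuji–Trost (3+2) heteroannulation of ortho-halophenols with 1,3-dienes, known only with aryl transfer to an unsubstituted CH2 terminus, and the cationic Heck α-arylation of enol ethers; their union on a 1-silyloxy diene is the new element. The dihydrofuran ring closes in the 5-exo mode (O attacks C2 and the C3=C4 unit stays outside the ring as the isopropenyl group), in preference to the seven-membered alternative at C4. The C3 stereocentre of the product is set in the migratory insertion by the chiral ligand, which selects the enantioface of the enol ether; the C2 stereocentre is set relative to it, either by delivery of palladium-bound phenoxide to the palladium-bearing face (overall suprafacial addition to the E alkene) or, if the allyl unit exchanges faces, by allylic 1,3-strain that keeps the small C3–H in the allyl plane, and both courses lead to the 2,3-trans product. The step needs aryl transfer to C1 and not to the CH2 end C4: the silyloxy donor polarises the cationic insertion toward C1, the methyl group on C3 disfavours the alternative tertiary alkylpalladium, and the bulky, poorly leaving OTIPS group (unlike an enol ester) suppresses β-oxygen elimination.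

**Step 4**
Reactants: 5 1-[(2S,3R)-6-hydroxy-2-(prop-1-en-2-yl)-3-[(triisopropylsilyl)oxy]-2,3-dihydro-1-benzofuran-5-yl]ethan-1-one
Product: 6 1-[(2S,3R)-3,6-dihydroxy-2-(prop-1-en-2-yl)-2,3-dihydro-1-benzofuran-5-yl]ethan-1-one
Conditions: TBAF, AcOH (1:1), THF, 0 °C to rt
Reagents that add atoms: none
Why: Fluoride-induced silyl ether cleavage breaks only the Si–O bond, so both stereocentres are untouched, and the acetic acid buffer keeps the medium from becoming basic enough to disturb the allylic aryl ether.

**Step 5**
Reactants: 7 but-2-yn-1-ol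
Product: 8 (Z)-2-(tributylstannyl)but-2-en-1-ol
Conditions: Bu3SnH, [Cp*RuCl]4 (1–2 mol %), CH2Cl2, rt
Reagents that add atoms: tributyltin hydride, CCCC[SnH](CCCC)CCCC
Why: Ruthenium-catalysed trans-hydrostannation of a propargylic alcohol: the hydroxyl group steers tin to the proximal alkyne carbon and H and Sn are delivered anti, so that tin ends up cis to the methyl group (Z).

**Step 6**
Reactants: 8 (Z)-2-(tributylstannyl)but-2-en-1-ol
Product: 10 (2Z)-2-(hydroxymethyl)but-2-enoic acid, via dilithio alkoxide 9 (not isolated)
Conditions: n-BuLi (2.2 equiv), THF, −78 to −40 °C; CO2 (gas), −78 °C to rt; cold dilute aq. HCl work-up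
Reagents that add atoms: carbon dioxide, O=C=O; n-butyllithium, [Li]CCCC (lithium of intermediate 9 only)
Why: Tin–lithium exchange after O-deprotonation should give a configurationally stable alkenyllithium, and carboxylation with CO2 proceeds with retention, which fixes the methyl group cis to the carboxyl group (Z).

**Step 7**
Reactants: 10 (2Z)-2-(hydroxymethyl)but-2-enoic acid
Product: 11 (2Z)-2-[(acetyloxy)methyl]but-2-enoic acid
Conditions: Ac2O (1.2 equiv), pyridine, CH2Cl2, 0 °C to rt; dilute aq. HCl work-up
Reagents that add atoms: acetic anhydride, CC(=O)OC(C)=O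
Why: Nucleophilic acyl substitution (O-acetylation) at the primary allylic hydroxyl; no nucleophilic catalyst such as DMAP is used, so that the Z-enoic acid is neither isomerised nor attacked at its allylic position.

**Step 8**
Reactants: 6 1-[(2S,3R)-3,6-dihydroxy-2-(prop-1-en-2-yl)-2,3-dihydro-1-benzofuran-5-yl]ethan-1-one; 11 (2Z)-2-[(acetyloxy)methyl]but-2-enoic acid
Product: 12 (2S,3S)-5-acetyl-6-hydroxy-2-(prop-1-en-2-yl)-2,3-dihydro-1-benzofuran-3-yl (2Z)-2-[(acetyloxy)methyl]but-2-enoate
Conditions: PPh3 (1.5 equiv), DIAD (1.6 equiv), toluene, −20 °C (betaine formed first); then 11 (1.5 equiv) and 6, −20 °C to rt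
Reagents that add atoms: none
Why: Mitsunobu esterification: the carboxylate of 11 displaces the oxyphosphonium group at C3 from the rear (SN2), which inverts C3 from R to S and converts the 2,3-trans alcohol into the 2,3-cis ester, while the far less acidic, hydrogen-bonded 6-OH is not engaged and the Z-acid never becomes an acyl electrophile, so its geometry is kept.

**Compound list**

1 | 1-(2,4-dihydroxyphenyl)ethan-1-one (2,4-dihydroxyacetophenone) | CC(=O)c1ccc(O)cc1O | starting material
2 | 1-(2,4-dihydroxy-5-iodophenyl)ethan-1-one | CC(=O)c1cc(I)c(O)cc1O | intermediate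
3 | 3-methylbut-2-enal | CC(C)=CC=O | starting material
4 | (E)-triisopropyl[(3-methylbuta-1,3-dien-1-yl)oxy]silane | C=C(C)/C=C/O[Si](C(C)C)(C(C)C)C(C)C | intermediate
5 | 1-[(2S,3R)-6-hydroxy-2-(prop-1-en-2-yl)-3-[(triisopropylsilyl)oxy]-2,3-dihydro-1-benzofuran-5-yl]ethan-1-one (2,3-trans) | C=C(C)[C@@H]1Oc2cc(O)c(C(C)=O)cc2[C@H]1O[Si](C(C)C)(C(C)C)C(C)C | intermediate
6 | 1-[(2S,3R)-3,6-dihydroxy-2-(prop-1-en-2-yl)-2,3-dihydro-1-benzofuran-5-yl]ethan-1-one (2,3-trans) | C=C(C)[C@@H]1Oc2cc(O)c(C(C)=O)cc2[C@H]1O | intermediate
7 | but-2-yn-1-ol | CC#CCO | starting material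
8 | (Z)-2-(tributylstannyl)but-2-en-1-ol | C/C=C(\[Sn](CCCC)(CCCC)CCCC)CO | intermediate
9 | lithium 2-lithiobut-2-en-1-olate (lithium cis to the C4 methyl group) | C/C=C(\[Li])CO[Li] | intermediate (not isolated)
10 | (2Z)-2-(hydroxymethyl)but-2-enoic acid | C/C=C(\C(=O)O)CO | intermediate
11 | (2Z)-2-[(acetyloxy)methyl]but-2-enoic acid | C/C=C(\C(=O)O)COC(C)=O | intermediate
12 | (2S,3S)-5-acetyl-6-hydroxy-2-(prop-1-en-2-yl)-2,3-dihydro-1-benzofuran-3-yl (2Z)-2-[(acetyloxy)methyl]but-2-enoate (2,3-cis) | C=C(C)[C@@H]1Oc2cc(O)c(C(C)=O)cc2[C@@H]1OC(=O)/C(=C\C)COC(C)=O | target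

**Step count**

Total step count: 8. Longest linear sequence: 4 steps (1 → 2 → 5 → 6 → 12; the branches from 3 and from 7 are equally long).

**Steps most likely to fail**

Step 3. Several processes may spoil it:
- aryl transfer to the unsubstituted C4 end of the diene instead of the oxygenated C1;
- β-hydride or β-silyloxy elimination from the allylpalladium species before ring closure;
- transfer of the silyl group from the dienol ether to the phenoxide;
- poor enantioface selection;
- ring closure on the allyl face that gives the 2,3-cis isomer.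

The fallback uses known chemistry, sets out from 2 and comes back at 6. Zirconocene-hydrochloride-catalysed hydroboration of 2-methylbut-1-en-3-yne with pinacolborane should give (E)-4,4,5,5-tetramethyl-2-(3-methylbuta-1,3-dien-1-yl)-1,3,2-dioxaborolane F1. Suzuki–Miyaura coupling of F1 with 2 (Pd(PPh3)4, K2CO3, dioxane/H2O, 80 °C) should give 1-{2,4-dihydroxy-5-[(1E)-3-methylbuta-1,3-dien-1-yl]phenyl}ethan-1-one F2. Shi epoxidation (D-fructose-derived ketone, Oxone, pH about 10, 0 °C) should act on the trans-disubstituted styrene-type double bond and give 1-{2,4-dihydroxy-5-[(2R,3R)-3-(prop-1-en-2-yl)oxiran-2-yl]phenyl}ethan-1-one F3; the (R,R) sense is expected by analogy with trans-β-methylstyrene. The neighbouring phenoxide should open F3 at the allylic carbon with inversion (K2CO3, MeOH if not spontaneous); a trans epoxide opened with inversion gives the 2,3-trans diol 6.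

Step 8. The oxyphosphonium intermediate at the electron-rich benzylic C3 may ionise, which would cause loss of inversion and elimination to the aromatic benzofuran. Free phosphine may also attack the acetoxymethyl enoate.

The fallback avoids breaking the C3–O bond, sets out from 2 and 11 and comes back at 12.
- O-Alkylation of the free 4-OH of 2 with chloroacetone (K2CO3, acetone) should give 1-[2-hydroxy-5-iodo-4-(2-oxopropoxy)phenyl]ethan-1-one F4.
- Palladium-catalysed formylation (PdCl2(PPh3)2, CO, HCO2Na, DMF, 100 °C) should give 5-acetyl-4-hydroxy-2-(2-oxopropoxy)benzaldehyde F5.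
- A proline-catalysed intramolecular aldol reaction (5-enolexo, proline antipode chosen for this series) should give the cis aldol 1-[(2R,3S)-5-acetyl-3,6-dihydroxy-2,3-dihydro-1-benzofuran-2-yl]ethan-1-one F6.
- Wittig methylenation of the alkyl ketone (excess Ph3P=CH2, THF, 0 °C; the aryl ketone is shielded as its phenoxide) should give 1-[(2S,3S)-3,6-dihydroxy-2-(prop-1-en-2-yl)-2,3-dihydro-1-benzofuran-5-yl]ethan-1-one F7.
- Acid 11 is converted with 1-chloro-N,N,2-trimethylprop-1-en-1-amine (CH2Cl2, 0 °C) into (2Z)-2-(chlorocarbonyl)but-2-en-1-yl acetate F8, which should acylate the C3 hydroxyl of F7 (pyridine, CH2Cl2, −20 °C) with retention to give 12.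

Step 6. Tin–lithium exchange on the hindered internal alkenylstannane may be incomplete, or the double-bond geometry may be lost at the alkenyllithium stage or during acidic work-up.

The fallback replaces lithiation by carbonylation, sets out from 8 and comes back at 10. Iododestannylation (I2, CH2Cl2, 0 °C) should give (Z)-2-iodobut-2-en-1-ol F9 with retention. Palladium-catalysed methoxycarbonylation (PdCl2(PPh3)2, CO 1 atm, MeOH, Et3N, 50 °C) should give methyl (2Z)-2-(hydroxymethyl)but-2-enoate F10. Hydrolysis (LiOH, THF/H2O, 0 °C, then cold dilute acid) should give 10.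

**Further compounds**

F1 | step 3 | (E)-4,4,5,5-tetramethyl-2-(3-methylbuta-1,3-dien-1-yl)-1,3,2-dioxaborolane | C=C(C)/C=C/B1OC(C)(C)C(C)(C)O1
F2 | step 3 | 1-{2,4-dihydroxy-5-[(1E)-3-methylbuta-1,3-dien-1-yl]phenyl}ethan-1-one | C=C(C)/C=C/c1cc(C(C)=O)c(O)cc1O
F3 | step 3 | 1-{2,4-dihydroxy-5-[(2R,3R)-3-(prop-1-en-2-yl)oxiran-2-yl]phenyl}ethan-1-one | C=C(C)[C@H]1O[C@@H]1c1cc(C(C)=O)c(O)cc1O
F4 | step 8 | 1-[2-hydroxy-5-iodo-4-(2-oxopropoxy)phenyl]ethan-1-one | CC(=O)COc1cc(O)c(C(C)=O)cc1I
F5 | step 8 | 5-acetyl-4-hydroxy-2-(2-oxopropoxy)benzaldehyde | CC(=O)COc1cc(O)c(C(C)=O)cc1C=O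
F6 | step 8 | 1-[(2R,3S)-5-acetyl-3,6-dihydroxy-2,3-dihydro-1-benzofuran-2-yl]ethan-1-one | CC(=O)[C@@H]1Oc2cc(O)c(C(C)=O)cc2[C@@H]1O
F7 | step 8 | 1-[(2S,3S)-3,6-dihydroxy-2-(prop-1-en-2-yl)-2,3-dihydro-1-benzofuran-5-yl]ethan-1-one | C=C(C)[C@@H]1Oc2cc(O)c(C(C)=O)cc2[C@@H]1O
F8 | step 8 | (2Z)-2-(chlorocarbonyl)but-2-en-1-yl acetate | C/C=C(\C(Cl)=O)COC(C)=O
F9 | step 6 | (Z)-2-iodobut-2-en-1-ol | C/C=C(\I)CO
F10 | step 6 | methyl (2Z)-2-(hydroxymethyl)but-2-enoate | C/C=C(\C(=O)OC)CO
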